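**Assumptions.** Dimethyl (R)-malate (1) and 4-(benzyloxy)-3-methoxybenzyl chloride (2) are purchased. Both phenols are carried as benzyl ethers and released in the last step. The target is (2R,3S,4R)-2-(4-hydroxy-3-methoxyphenyl)-4-(4-hydroxy-3-methoxybenzyl)-3-(hydroxymethyl)oxolan-4-ol, an 8'-hydroxylariciresinol.

## Retrosynthesis
1. The target comes from the bis-benzyl ether 9 by hydrogenolysis.
2. The only ring, the tetrahydrofuran, is closed last. Anodic dehydrogenative coupling of the benzylic C7–H with the C9'–OH of triol 8 forms the C7–O bond and sets C7 (2,3-trans).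
3. Triol 8 comes from reducing a pivaldehyde-derived dioxolanone (7). Benzylating the dioxolanone enolate of 6 with retention (self-regeneration of stereocentres) sets the tertiary carbinol C8' (malate C2).
4. The C8 stereocentre is set earlier by the anti-selective Fráter–Seebach benzylation of dimethyl (R)-malate.

## Route

**Step 1**
Reactants: 1 (dimethyl (R)-malate); 2 (4-(benzyloxy)-3-methoxybenzyl chloride)
Product: 3, dimethyl (2R,3S)-3-[4-(benzyloxy)-3-methoxybenzyl]-2-hydroxysuccinate
Conditions: LDA (2.3 equiv), THF, –78 → –20 °C; then 2 (1.2 equiv), NaI (0.2 equiv), DMPU, –20 → 0 °C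
Reagents that add atoms: 2, COc1cc(CCl)ccc1OCc1ccccc1 (the ArCH2 group)
Why: This is a Fráter–Seebach alkylation. The alkoxide/ester-enolate dianion is chelated, and the electrophile enters anti to the C1 ester, giving the 2,3-anti (2R,3S) product, so C8 is set relative to the malate centre.

**Step 2**
Reactants: 3
Product: 4, (2R,3S)-3-[4-(benzyloxy)-3-methoxybenzyl]-2-hydroxysuccinic acid
Conditions: LiOH·H2O (4 equiv), THF/H2O 3:1, 0 °C → rt; then 1 M HCl to pH 2
Reagents that add atoms: none
Why: Mild saponification of both esters. Neither stereocentre is affected at 0 °C, and the benzyl ethers are stable.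

**Step 3**
Reactants: 4; 5 (pivaldehyde)
Product: 6, (2S)-2-[(2R,5R)-2-tert-butyl-4-oxo-1,3-dioxolan-5-yl]-3-[4-(benzyloxy)-3-methoxyphenyl]propanoic acid
Conditions: 5 (3 equiv), TsOH·H2O (5 mol %), pentane, reflux, Dean–Stark
Reagents that add atoms: pivaldehyde, CC(C)(C)C=O (adds the acetal CH–tBu)
Why: Acid-catalysed acetalisation of the α-hydroxy acid gives the five-membered dioxolanone. The thermodynamically preferred 2,5-cis isomer (tBu cis to the side chain) is obtained, and the acetal stereocentre is a transient relay derived from the malate centre, with no external chiral element.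

**Step 4**
Reactants: 6; 2
Product: 7, (2S)-2-[(2R,5R)-2-tert-butyl-5-[4-(benzyloxy)-3-methoxybenzyl]-4-oxo-1,3-dioxolan-5-yl]-3-[4-(benzyloxy)-3-methoxyphenyl]propanoic acid
Conditions: LDA (2.4 equiv), THF/DMPU, –78 °C, 30 min; then 2 (1.3 equiv), –78 → –40 °C
Reagents that add atoms: 2, COc1cc(CCl)ccc1OCc1ccccc1 (the ArCH2 group)
Why: Seebach alkylation with self-regeneration of stereocentres. The carboxylate is inert, the ring enolate is benzylated trans to tBu (on the face the H occupied), so the quaternary carbinol C8' forms with retention as R.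

**Step 5**
Reactants: 7
Product: 8, (2R,3R)-2,3-bis[4-(benzyloxy)-3-methoxybenzyl]butane-1,2,4-triol
Conditions: LiAlH4 (6 equiv), THF, 0 → 65 °C, 4 h; Rochelle-salt work-up
Reagents that add atoms: none
Why: LiAlH4 reduces the carboxylate and opens and reduces the dioxolanone (pivaldehyde leaves as neopentyl alcohol), giving the triol with both stereocentres untouched.

**Step 6**
Reactants: 8
Product: 9, (2R,3S,4R)-2-[4-(benzyloxy)-3-methoxyphenyl]-4-[4-(benzyloxy)-3-methoxybenzyl]-3-(hydroxymethyl)oxolan-4-ol
Conditions: undivided cell, graphite anode/Pt cathode, constant current (5 mA, ~2.3 F/mol), nBu4NBF4 (0.1 M), HFIP/MeCN 1:4, 2,4,6-collidine (1 equiv), rt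
Reagents that add atoms: none (H2 evolves at the cathode)
Why: Proposed new method: anodic dehydrogenative C(sp3)–H/O–H cycloetherification of an unprotected 1,2,4-triol with a free tertiary alcohol.
- Mechanism: the electron-rich aryl ring is oxidised to its radical cation in HFIP. Collidine removes a benzylic proton, and further oxidation gives the p-alkoxybenzylic cation, which the tethered C9'–OH captures in a five-membered closure. Protons are reduced at the cathode.
- Closest known reaction: anodic or DDQ-type benzylic C–H etherification of 4-arylbutanols to 2-aryl-THFs, not shown on a polyol of this kind.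
- Regiochemistry: C7 is favoured over C7', whose cation is destabilised by two β-oxygens. The other hydroxyls could only form oxetanes.
- Stereochemistry: reversible ionisation in HFIP favours Ar trans to C9 and trans to C7', so C7 is R.

**Step 7**
Reactants: 9
Product: 10, the target
Conditions: H2 (1 atm), 10% Pd/C, EtOAc/EtOH 1:1, rt, 1–2 h
Reagents that add atoms: none (only H is added; toluene is lost)
Why: Hydrogenolysis of the two aryl benzyl ethers leaves the THF C–O bond and all stereocentres intact.

## Compound list
1 | dimethyl (R)-malate | COC(=O)C[C@@H](O)C(=O)OC | starting material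
2 | 4-(benzyloxy)-3-methoxybenzyl chloride | COc1cc(CCl)ccc1OCc1ccccc1 | starting material
3 | dimethyl (2R,3S)-3-[4-(benzyloxy)-3-methoxybenzyl]-2-hydroxysuccinate | COC(=O)[C@@H](Cc1ccc(OCc2ccccc2)c(OC)c1)[C@@H](O)C(=O)OC | intermediate
4 | (2R,3S)-3-[4-(benzyloxy)-3-methoxybenzyl]-2-hydroxysuccinic acid | OC(=O)[C@@H](Cc1ccc(OCc2ccccc2)c(OC)c1)[C@@H](O)C(=O)O | intermediate
5 | pivaldehyde | CC(C)(C)C=O | starting material
6 | dioxolanone acid (2S)-2-[(2R,5R)-2-tBu-4-oxo-1,3-dioxolan-5-yl]-3-aryl-propanoic acid | OC(=O)[C@@H](Cc2ccc(OCc3ccccc3)c(OC)c2)[C@H]1O[C@@H](C(C)(C)C)OC1=O | intermediate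
7 | 5-benzylated dioxolanone acid | OC(=O)[C@@H](Cc2ccc(OCc3ccccc3)c(OC)c2)[C@@]1(Cc4ccc(OCc5ccccc5)c(OC)c4)O[C@@H](C(C)(C)C)OC1=O | intermediate
8 | (2R,3R)-2,3-bis[4-(benzyloxy)-3-methoxybenzyl]butane-1,2,4-triol | OC[C@@H](Cc1ccc(OCc2ccccc2)c(OC)c1)[C@](O)(Cc1ccc(OCc2ccccc2)c(OC)c1)CO | intermediate
9 | bis-O-benzyl tetrahydrofuran | COc1cc(C[C@]2(O)CO[C@@H](c3ccc(OCc4ccccc4)c(OC)c3)[C@@H]2CO)ccc1OCc1ccccc1 | intermediate
10 | target (2R,3S,4R)-oxolan-4-ol | COc1cc(C[C@]2(O)CO[C@@H](c3ccc(O)c(OC)c3)[C@@H]2CO)ccc1O | target

## Totals
Total steps: 7. Longest linear sequence: 7 (from 1).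

## Three steps most likely to fail
1. **Step 6 (new method).**
   - Risks: over-oxidation of the more electron-rich, ether-activated product; competing oxidation at C7'; and fragmentation of the β-hydroxy arene radical cation.
   - Fallback (known chemistry, different approach): in step 1 use 4-benzyloxy-3-methoxybenzaldehyde in a Fráter-type aldol instead of 2. Carry the benzylic alcohol through steps 2–5, then close the ring by acid-catalysed dehydrative cyclisation (TsOH or Sc(OTf)3). The benzylic cation makes the C7 configuration thermodynamic.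
2. **Step 4.**
   - Risk: the acetal must be cis in step 3; a trans acetal, or a hindered branched side chain, would give the C8' epimer or poor conversion.
   - Fallback: oxidise 3 with Dess–Martin periodinane to the α-keto ester and add ArCH2MgCl under chelation control, then separate the diastereomers.
3. **Step 1.**
   - Risks: the electron-rich benzylic chloride may give low yield or poor anti selectivity.
   - Fallback: reverse the order. Benzylate the malate-derived dioxolanone at C8' first (Seebach), then alkylate the side-chain carboxylate dianion to set C8, separating the diastereomers.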